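The constants are those of an exercise; the run is a simulation.

The easy step came first: catalyst intermediate E gives up target with a half-life of 0.73 min, so I looked elsewhere in the cycle for the slow step.

    substrate + free catalyst → catalyst intermediate A (k1 = 392 /M/h)
    catalyst intermediate A → catalyst intermediate B (k2 = 105 /h)
    coupling partner + catalyst intermediate B ⇌ catalyst intermediate C (K3 = 23 /M, k3 = 87.0 /M/h)
    catalyst intermediate C ⇌ released group + catalyst intermediate D (K4 = 6.78 M, k4 = 48.1 /h)
    catalyst intermediate D → catalyst intermediate E (k5 = 2210 /h)
    catalyst intermediate E → free catalyst + target (k6 = 57.3 /h)
    substrate + released group ⇌ idle adduct, settled at all times (K7 = 9.6 /M)

| flask | substrate | coupling partner | free catalyst | time |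
|---|---|---|---|---|
| green | 0.11 M | 0.100 M (fed, over 10 h) | 1.1 mM | 10 h |
| violet | 0.11 M | 0.210 M (fed, over 10 h) | 1.1 mM | 10 h |

- amounts and yields of released group count idle adduct too
- what has gone from substrate into another species counts as reacted, even if it can come back
- run time (green): 10 h

* part of the substrate that has reacted at the end, green
* part of the substrate that has reacted at the end, violet
* what raising the concentration of coupling partner from its lowest to its highest value here does to the part of the substrate that has reacted (changes below 5 percentage points count as none) (it rises / no change / it falls)

I counted in fractions of the substrate charge and froze two things: the partner as a straight ramp up to its full charge, unconsumed, and the substrate at its charge. With the full green charge present, forward capture of catalyst intermediate B still has a half-life of 0.080 h, longer than that last step, so while the partner was low I took capture as the rate-limiting step and catalyst intermediate B as the resting state.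

In one extreme the whole catalyst charge waits as catalyst intermediate B for the whole run. Target is then the capture constant times catalyst, partner charge and dosing time, divided by two and by the substrate charge: 43.5% green, 91.3% violet.

In the other extreme the catalyst stays shared throughout as at the end of the feed. The other steps cost 4.28 min per turn, which is 0.621 capture times at full partner in green and 1.30 in violet. That gives 26.8% green and 39.6% violet. This shared capture yield, the ceiling divided by one plus that ratio, is what I carried. I expected the flask near the lower extreme, and allowed for partner use and falling substrate by committing to the lower figure.

Each released group can also hold a substrate as idle adduct, and the equilibrium constant times the substrate charge is 1.06. Solving that balance gave adduct fractions of 10.7% green and 13.2% violet. My reacted parts were therefore 37.5% green and 52.8% violet, a rise of 15 percentage points.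

The forecast gave 36% (31% to 41%) for green and 55% (48% to 62%) for violet, and said it rises. Its grounds: “its low concentration keeps capture by intermediate B rate-limiting”.

The simulation gave 35.3% green and 54.7% violet, so it rises, by 19 points.

Violet's target at the end, 40.7%, stood close to its shared capture yield, with 79% of the partner charge still unbound. In the neighbouring flask, violet with 0.19 M of substrate, the ceiling drops to 52.9%. The other steps then cost 3.70 min, so the yield is 24.9%. With the equilibrium constant times its substrate charge at 1.82, the reacted part comes to 38.1%. That flask gave 25.7% target and 39.6% reacted.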